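**Retrosynthetic overview**

- The sulfate goes on last, on the hydroxyl between the olefin and the formyl group, with the catechol masked in the flask. The formyl group comes from ortho-lithiation between two MOM ethers, and the C9=C11 olefin from dehydration of the carbinol formed from an aryllithium and a decalin C9-carbaldehyde.
- The decalin aldehyde is cut at C1–C2, C4–C5 and C9–C10 into two pieces. (R)-Citronellal supplies C5–C10, C1, C11 and the C8 and C10 methyl groups, and its stereocentre is C8. Prenyl phenyl sulfone supplies C2–C3–C4 with the geminal methyl groups.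
- Enabling feature: in ring A the gem-dimethyl carbon C4 and C2 are the two ends of a 3-methylbut-2-enyl unit. It bridges C1 (an allylic methyl carbon of citronellal's isopropylidene group) and the ring-fusion carbon C5 (its olefinic CH). A prenyl sulfone is nucleophilic at C2 and, once ionised, electrophilic at C4; the E C5=C10 olefin and a C9=C11 enol ester then turn the cation into trans-fused rings A and B.
- Rings A and B form together in one flask (A by C4–C5, B by C9–C10). C8 steers the absolute sense and is then inverted through the C8=C9 enal and face-selective hydrogenation. The arene ring is bought.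

Key step: step 4

Remark: terpenoid carbons are numbered C1–C11 as in drimanes (C11 is the benzylic carbon); the aryl hydrogen sulfate is taken through work-up as its sodium salt and is listed in the neutral form.

**Step 1**
Reactants: 1 (R)-citronellal, (3R)-3,7-dimethyloct-6-enal
Product: 2 (3R)-3,7-dimethylocta-1,6-dien-1-yl pivalate (E/Z mixture at the enol ester)
Conditions: Piv2O, Et3N, DMAP (cat.), toluene, 90 °C
Reagents that add atoms: pivalic anhydride CC(C)(C)C(=O)OC(=O)C(C)(C)C
Why: Enol ester formation (base-mediated O-acylation of the aldehyde enolate) turns the aldehyde into the weakly nucleophilic C9=C11 terminator that should survive the next operations; the stereocentre is β to the carbonyl and untouched, and the enol ester geometry is irrelevant because C9 later becomes sp2.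

**Step 2**
Reactants: 2 (3R)-3,7-dimethylocta-1,6-dien-1-yl pivalate
Product: 3 (3R,6E)-8-hydroxy-3,7-dimethylocta-1,6-dien-1-yl pivalate
Conditions: SeO2 (cat.), t-BuOOH, CH2Cl2, 0 °C → rt
Reagents that add atoms: tert-butyl hydroperoxide CC(C)(C)OO
Why: Catalytic selenium dioxide allylic oxidation (ene reaction, then [2,3]-sigmatropic shift) should hydroxylate the E-methyl group of the electron-rich trisubstituted olefin in preference to the acyloxy-substituted one, which fixes the E geometry of the later C5=C10 olefin.

**Step 3**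
Reactants: 3 (3R,6E)-8-hydroxy-3,7-dimethylocta-1,6-dien-1-yl pivalate
Product: 4 (3R,6E)-8-bromo-3,7-dimethylocta-1,6-dien-1-yl pivalate
Conditions: PBr3, pyridine (cat.), Et2O, −20 → 0 °C
Reagents that add atoms: phosphorus tribromide BrP(Br)Br
Why: SN2 bromination of the primary allylic alcohol at low temperature (as for geraniol to geranyl bromide) should proceed without allylic transposition and keep the E geometry.

**Step 4**
Reactants: 4 (3R,6E)-8-bromo-3,7-dimethylocta-1,6-dien-1-yl pivalate; 5 prenyl phenyl sulfone, [(3-methylbut-2-en-1-yl)sulfonyl]benzene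
Product: 9 (2R,4aS,8aS)-2,5,5,8a-tetramethyl-1,2,3,4,4a,5,8,8a-octahydronaphthalene-1-carbaldehyde (C1 epimers), via lithiated sulfone 6 (not isolated), via allylic sulfone 7 (not isolated), via chloroalkyl pivalate 8 (not isolated)
Conditions: 5, n-BuLi, THF, −78 °C; then 4, −78 → −30 °C; THF removed, CH2Cl2, EtAlCl2, −78 → −20 °C; H2O, rt
Reagents that add atoms: none
Why: The sulfone-stabilised carbanion 6 is alkylated at its α-carbon by the primary allylic bromide (SN2, the classical sulfone-anion isoprenoid coupling), which forms C1–C2 and leaves the E C5=C10 olefin untouched; EtAlCl2 then ionises the allylic C–S bond of 7 (the known Lewis-acid ionisation of allylic sulfones to allyl cations) to a 1,1-dimethylallyl cation. Its tertiary terminus C4 is attacked by C5 of the trisubstituted olefin to close ring A (6-endo with respect to the olefin; the allyl double bond ends endocyclic as C2=C3 once ion-pair return lets the cation adopt the cisoid geometry, as in the geranyl–linalyl–terpinyl manifold), and the developing C10 cation is captured anti by C9 of the enol pivalate to close ring B (6-exo), as in cation–olefin polycyclisations. Chloride quenches the acyloxycarbenium ion to 8, which water hydrolyses to the aldehyde. The chair–chair transition state should translate the E geometry into the trans ring fusion (C5–H anti to the C10 methyl), and the existing (R)-methyl centre at C8, equatorial to avoid a 1,3-diaxial clash with the C10 methyl, should fix the absolute sense as 5S,10S; C9 forms as a mixture that the next step erases. The step needs attack at C4 rather than C2 (only C4 closes a six-membered ring) and termination faster than hydride or methyl shifts, which the tethered enol ester is placed to provide.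

**Step 5**
Reactants: 9 (2R,4aS,8aS)-2,5,5,8a-tetramethyl-1,2,3,4,4a,5,8,8a-octahydronaphthalene-1-carbaldehyde
Product: 10 (4aS,8aS)-2,5,5,8a-tetramethyl-3,4,4a,5,8,8a-hexahydronaphthalene-1-carbaldehyde
Conditions: IBX, DMSO–fluorobenzene, 70 °C
Reagents that add atoms: none
Why: IBX dehydrogenation of the aldehyde through its enol removes the only β-hydrogen (at C8) and should give the tetrasubstituted C8=C9 enal, which erases the wrongly configured C8 centre and the C9 mixture.

**Step 6**
Reactants: 10 (4aS,8aS)-2,5,5,8a-tetramethyl-3,4,4a,5,8,8a-hexahydronaphthalene-1-carbaldehyde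
Product: 11 (2S,4aS,8aS)-2,5,5,8a-tetramethyldecahydronaphthalene-1-carbaldehyde (C1 configuration immaterial)
Conditions: H2 (4 atm), 10% Pd/C, EtOAc, rt
Reagents that add atoms: none
Why: Heterogeneous syn-hydrogenation should deliver hydrogen to the face of the C8=C9 olefin opposite the axial C10 methyl, which places the C8 methyl cis to it (8S), and it also saturates the C2=C3 olefin.

**Step 7**
Reactants: 12 benzene-1,2,4-triol
Product: 13 1,2,4-tris(methoxymethoxy)benzene
Conditions: MOMCl, i-Pr2NEt, CH2Cl2, 0 °C → rt, under N2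
Reagents that add atoms: chloromethyl methyl ether COCCl
Why: Williamson-type O-alkylation protects the three phenols as MOM ethers, which later direct the ring lithiation.

**Step 8**
Reactants: 13 1,2,4-tris(methoxymethoxy)benzene
Product: 14 1-bromo-2,4,5-tris(methoxymethoxy)benzene
Conditions: NBS, MeCN, 0 °C
Reagents that add atoms: N-bromosuccinimide O=C1CCC(=O)N1Br
Why: Electrophilic aromatic bromination should occur at the unhindered position that is para to one alkoxy group and ortho to another.

**Step 9**
Reactants: 14 1-bromo-2,4,5-tris(methoxymethoxy)benzene; 11 (2S,4aS,8aS)-2,5,5,8a-tetramethyldecahydronaphthalene-1-carbaldehyde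
Product: 16 [(2S,4aS,8aS)-2,5,5,8a-tetramethyldecahydronaphthalen-1-yl][2,4,5-tris(methoxymethoxy)phenyl]methanol (carbinol epimers), via aryllithium 15 (not isolated)
Conditions: n-BuLi, THF, −78 °C; then 11, −78 → 0 °C; H2O
Reagents that add atoms: none
Why: Bromine–lithium exchange and 1,2-addition of the aryllithium to the hindered aldehyde form the C11–aryl bond; the carbinol and C9 epimers converge in the next step.

**Step 10**
Reactants: 16 the benzylic carbinol
Product: 17 1-{(E)-[(2S,4aS,8aS)-2,5,5,8a-tetramethyloctahydronaphthalen-1(2H)-ylidene]methyl}-2,4,5-tris(methoxymethoxy)benzene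
Conditions: methyl N-(triethylammoniosulfonyl)carbamate (Burgess reagent), toluene, 50 °C
Reagents that add atoms: none
Why: Dehydration through the sulfamate ester (syn elimination or, for this electron-rich benzylic system, ionisation and loss of the C9 proton) can involve only the single β-hydrogen at C9 and should give the E olefin, in which the aryl group lies on the C8 side, away from the quaternary C10.

**Step 11**
Reactants: 17 the tris-MOM aryl olefin
Product: 19 2,3,6-tris(methoxymethoxy)-5-{(E)-[(2S,4aS,8aS)-2,5,5,8a-tetramethyloctahydronaphthalen-1(2H)-ylidene]methyl}benzaldehyde, via ring-lithiated arene 18 (not isolated)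
Conditions: n-BuLi, TMEDA, THF, −78 → −20 °C; DMF; H2O
Reagents that add atoms: N,N-dimethylformamide CN(C)C=O
Why: Directed ortho-metalation should occur at the ring position flanked by two MOM ethers, and formylation of the aryllithium with DMF installs the aldehyde there.

**Step 12**
Reactants: 19 the tris-MOM aldehyde
Product: 20 2,3,6-trihydroxy-5-{(E)-[(2S,4aS,8aS)-2,5,5,8a-tetramethyloctahydronaphthalen-1(2H)-ylidene]methyl}benzaldehyde
Conditions: HCl (1 M in MeOH), 0 °C → rt; aqueous work-up
Reagents that add atoms: none
Why: Acid-catalysed acetal exchange with methanol cleaves the three MOM ethers; dilute acid in methanol at low temperature is chosen so that the freed ortho-hydroxyl does not add to the trisubstituted olefin.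

**Step 13**
Reactants: 20 the trihydroxy aldehyde
Product: 23 2-formyl-3,4-dihydroxy-6-{(E)-[(2S,4aS,8aS)-2,5,5,8a-tetramethyloctahydronaphthalen-1(2H)-ylidene]methyl}phenyl hydrogen sulfate, via catechol phenylboronate 21 (not isolated), via sulfated boronate 22 (not isolated)
Conditions: PhB(OH)2, pyridine, 4 Å MS, rt; then SO3·pyridine, 45 °C; aqueous work-up at pH 7
Reagents that add atoms: sulfur trioxide–pyridine complex [O-]S(=O)(=O)[n+]1ccccc1
Why: Phenylboronic acid condenses selectively with the catechol to a cyclic boronate, so O-sulfation can occur only at the remaining hydroxyl between the olefin and the formyl group; the boronate hydrolyses on aqueous work-up.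

**Compound list**

1 | (R)-citronellal, (3R)-3,7-dimethyloct-6-enal | C[C@H](CCC=C(C)C)CC=O | starting material
2 | (3R)-3,7-dimethylocta-1,6-dien-1-yl pivalate (E/Z at the enol ester) | C[C@H](CCC=C(C)C)C=COC(=O)C(C)(C)C | intermediate
3 | (3R,6E)-8-hydroxy-3,7-dimethylocta-1,6-dien-1-yl pivalate | C[C@H](CC/C=C(\C)CO)C=COC(=O)C(C)(C)C | intermediate
4 | (3R,6E)-8-bromo-3,7-dimethylocta-1,6-dien-1-yl pivalate | C[C@H](CC/C=C(\C)CBr)C=COC(=O)C(C)(C)C | intermediate
5 | prenyl phenyl sulfone, [(3-methylbut-2-en-1-yl)sulfonyl]benzene | CC(C)=CCS(=O)(=O)c1ccccc1 | starting material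
6 | lithiated sulfone (lithium on the carbon next to sulfur of 5) | [Li]C(C=C(C)C)S(=O)(=O)c1ccccc1 | intermediate
7 | (3R,6E)-3,7,11-trimethyl-9-(phenylsulfonyl)dodeca-1,6,10-trien-1-yl pivalate (C9 epimers) | C[C@H](CC/C=C(\C)CC(C=C(C)C)S(=O)(=O)c1ccccc1)C=COC(=O)C(C)(C)C | intermediate
8 | chloro[(2R,4aS,8aS)-2,5,5,8a-tetramethyl-1,2,3,4,4a,5,8,8a-octahydronaphthalen-1-yl]methyl pivalate | C[C@@H]1CC[C@H]2C(C)(C)C=CC[C@]2(C)C1C(Cl)OC(=O)C(C)(C)C | intermediate
9 | (2R,4aS,8aS)-2,5,5,8a-tetramethyl-1,2,3,4,4a,5,8,8a-octahydronaphthalene-1-carbaldehyde (trans-fused, C1 epimers) | C[C@@H]1CC[C@H]2C(C)(C)C=CC[C@]2(C)C1C=O | intermediate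
10 | (4aS,8aS)-2,5,5,8a-tetramethyl-3,4,4a,5,8,8a-hexahydronaphthalene-1-carbaldehyde | CC1=C(C=O)[C@@]2(C)CC=CC(C)(C)[C@@H]2CC1 | intermediate
11 | (2S,4aS,8aS)-2,5,5,8a-tetramethyldecahydronaphthalene-1-carbaldehyde (C1 unspecified) | C[C@H]1CC[C@H]2C(C)(C)CCC[C@]2(C)C1C=O | intermediate
12 | benzene-1,2,4-triol | Oc1ccc(O)c(O)c1 | starting material
13 | 1,2,4-tris(methoxymethoxy)benzene | COCOc1ccc(OCOC)c(OCOC)c1 | intermediate
14 | 1-bromo-2,4,5-tris(methoxymethoxy)benzene | COCOc1cc(OCOC)c(OCOC)cc1Br | intermediate
15 | [2,4,5-tris(methoxymethoxy)phenyl]lithium | COCOc1cc(OCOC)c(OCOC)cc1[Li] | intermediate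
16 | [(2S,4aS,8aS)-2,5,5,8a-tetramethyldecahydronaphthalen-1-yl][2,4,5-tris(methoxymethoxy)phenyl]methanol (epimers at the carbinol and ring C1) | C[C@H]1CC[C@H]2C(C)(C)CCC[C@]2(C)C1C(O)c1cc(OCOC)c(OCOC)cc1OCOC | intermediate
17 | 1-{(E)-[(2S,4aS,8aS)-2,5,5,8a-tetramethyloctahydronaphthalen-1(2H)-ylidene]methyl}-2,4,5-tris(methoxymethoxy)benzene | C[C@H]1CC[C@H]2C(C)(C)CCC[C@]2(C)/C1=C/c1cc(OCOC)c(OCOC)cc1OCOC | intermediate
18 | 17 lithiated at the ring carbon between the 2- and 4-MOM ethers | C[C@H]1CC[C@H]2C(C)(C)CCC[C@]2(C)/C1=C/c1cc(OCOC)c(OCOC)c([Li])c1OCOC | intermediate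
19 | 2,3,6-tris(methoxymethoxy)-5-{(E)-[(2S,4aS,8aS)-2,5,5,8a-tetramethyloctahydronaphthalen-1(2H)-ylidene]methyl}benzaldehyde | C[C@H]1CC[C@H]2C(C)(C)CCC[C@]2(C)/C1=C/c1cc(OCOC)c(OCOC)c(C=O)c1OCOC | intermediate
20 | 2,3,6-trihydroxy-5-{(E)-[(2S,4aS,8aS)-2,5,5,8a-tetramethyloctahydronaphthalen-1(2H)-ylidene]methyl}benzaldehyde | C[C@H]1CC[C@H]2C(C)(C)CCC[C@]2(C)/C1=C/c1cc(O)c(O)c(C=O)c1O | intermediate
21 | cyclic phenylboronate of the catechol of 20 (6-hydroxyl free) | C[C@H]1CC[C@H]2C(C)(C)CCC[C@]2(C)/C1=C/c1cc2OB(c3ccccc3)Oc2c(C=O)c1O | intermediate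
22 | hydrogen sulfate of 21 at the free hydroxyl | C[C@H]1CC[C@H]2C(C)(C)CCC[C@]2(C)/C1=C/c1cc2OB(c3ccccc3)Oc2c(C=O)c1OS(=O)(=O)O | intermediate
23 | 2-formyl-3,4-dihydroxy-6-{(E)-[(2S,4aS,8aS)-2,5,5,8a-tetramethyloctahydronaphthalen-1(2H)-ylidene]methyl}phenyl hydrogen sulfate | C[C@H]1CC[C@H]2C(C)(C)CCC[C@]2(C)/C1=C/c1cc(O)c(O)c(C=O)c1OS(=O)(=O)O | target

**Step count**

Total steps: 13. Longest linear sequence: 11 steps (steps 1–6 and 9–13, from (R)-citronellal); the arene branch is steps 7–8.

**Steps most likely to fail**

Step 4. Lithium salts and residual THF may blunt the Lewis acid. The allyl cation may also lose a proton to a diene, or the enol ester may terminate too slowly, which would give monocyclic or rearranged material or erode the trans fusion. The fallback sets out from 4 and returns at 11, with the two bonds made in separate steps. Li2CuCl4-catalysed coupling of 4 with (3-methylbut-3-en-1-yl)magnesium bromide should give (3R,6E)-3,7,11-trimethyldodeca-1,6,11-trien-1-yl pivalate F1. A hydrogen-atom-transfer-initiated radical–polar crossover bicyclisation (N,N′-bis(3,5-di-tert-butylsalicylidene)-1,2-ethanediaminocobalt, a divalent cobalt complex, with N-fluoro-2,4,6-trimethylpyridinium triflate and PhSiH3) should then convert the 1,1-disubstituted olefin selectively into the C4 cation. The same chair–chair closure and hydrolytic work-up should give (2R,4aS,8aS)-2,5,5,8a-tetramethyldecahydronaphthalene-1-carbaldehyde F2. IBX as in step 5 should give (4aS,8aS)-2,5,5,8a-tetramethyl-3,4,4a,5,6,7,8,8a-octahydronaphthalene-1-carbaldehyde F3, which is hydrogenated as in step 6 to 11.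

Step 6. The tetrasubstituted enal may hydrogenate sluggishly, and double-bond migration on palladium may erode the facial control at C8. The fallback sets out from 10 and returns at 11. Conjugate hydride delivery with [(Ph3P)CuH]6 in toluene, followed by protonation, should put the hydride on C8 from the face opposite the C10 methyl and give (2S,4aS,8aS)-2,5,5,8a-tetramethyl-1,2,3,4,4a,5,8,8a-octahydronaphthalene-1-carbaldehyde F4. The remaining unhindered ring olefin is then hydrogenated (H2, Pd/C) to 11.

Step 13. Masking of the catechol may be incomplete, or sulfation of the hindered, hydrogen-bonded phenol may be slow, so that regioisomeric or multiple sulfates form. The fallback sets out from 20 and returns at 23, using an isolable protecting group. t-Bu2Si(OTf)2 with 2,6-lutidine should bridge the catechol to give 2,2-di-tert-butyl-1,3,2-benzodioxasilole derivative of 20 with the flanked hydroxyl free F5. Sulfation with SO3·pyridine should give its hydrogen sulfate F6, and buffered HF·pyridine should remove the silylene to give 23.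

**Further compounds**

F1 | step 4 | (3R,6E)-3,7,11-trimethyldodeca-1,6,11-trien-1-yl pivalate | C[C@H](CC/C=C(\C)CCCC(C)=C)C=COC(=O)C(C)(C)C
F2 | step 4 | (2R,4aS,8aS)-2,5,5,8a-tetramethyldecahydronaphthalene-1-carbaldehyde (C1 epimers) | C[C@@H]1CC[C@H]2C(C)(C)CCC[C@]2(C)C1C=O
F3 | step 4 | (4aS,8aS)-2,5,5,8a-tetramethyl-3,4,4a,5,6,7,8,8a-octahydronaphthalene-1-carbaldehyde | CC1=C(C=O)[C@@]2(C)CCCC(C)(C)[C@@H]2CC1
F4 | step 6 | (2S,4aS,8aS)-2,5,5,8a-tetramethyl-1,2,3,4,4a,5,8,8a-octahydronaphthalene-1-carbaldehyde (C1 unspecified) | C[C@H]1CC[C@H]2C(C)(C)C=CC[C@]2(C)C1C=O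
F5 | step 13 | di-tert-butylsilylene derivative of the catechol of 20 (flanked hydroxyl free) | C[C@H]1CC[C@H]2C(C)(C)CCC[C@]2(C)/C1=C/c1cc2O[Si](C(C)(C)C)(C(C)(C)C)Oc2c(C=O)c1O
F6 | step 13 | hydrogen sulfate of F5 at the free hydroxyl | C[C@H]1CC[C@H]2C(C)(C)CCC[C@]2(C)/C1=C/c1cc2O[Si](C(C)(C)C)(C(C)(C)C)Oc2c(C=O)c1OS(=O)(=O)O
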